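The numbers in the tables are calculated with made-up constants, noise included.

At early times the autumn run, with more partner, runs ahead of the summer run: at 6.7 min it has turned 33.3 % of its starting material into target, against 19.2 %. Later both curves flatten, and at 46 min the shares stand at 51.1 % and 63.6 %.

| flask | starting material | partner | time |
|---|---|---|---|
| summer | 0.150 M | 0.375 M |  |
| autumn | 0.150 M | 0.560 M |  |
| noon | 0.0370 M | 0.375 M | 46 min |

| run | time / min | [target] / M |
|---|---|---|
| summer run | 1.8 | 0.0092 |
| summer run | 3.5 | 0.0194 |
| summer run | 6.7 | 0.0288 |
| summer run | 13 | 0.0504 |
| summer run | 24 | 0.0649 |
| summer run | 46 | 0.0766 |
| autumn run | 1.8 | 0.0182 |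
| autumn run | 3.5 | 0.0278 |
| autumn run | 6.7 | 0.0499 |
| autumn run | 13 | 0.0690 |
| autumn run | 24 | 0.0872 |
| autumn run | 46 | 0.0954 |

(standard deviation of a reading: 0.002 M)

- Overall: starting material + partner -> target.
- Constant volume, constant temperature.
- What is held in complexes is read along with the free species.
- "The second partner" is partner.
- An order is taken over about fifteen percent of the charge, up and down.

- the exponent of [partner] in the starting rate at the charge of the summer run (at the point where two percent of the starting material have become target)
- target in the noon run at 46 min, as a share of the starting material charged

I read the shortfall as a second exit for starting material beside the making of target, both first order in it. My number is then the branch odds ω, target share y at 46 min over the share not target, y/(1−y), read as a selectivity factor: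

ω summer = 1.04, ω autumn = 1.75

Under that reading the odds ignore the charge of starting material, so the noon run, with the summer partner charge and a quarter of its starting material, reads 51.1 % at the same time. To test whether one number is enough, I take g, partner at mid-course (charge less 0.5 of the target made), as a share of the summer charge:

g summer = 0.898, g autumn = 1.37, g noon = 0.975

n = ln(ω autumn/ω summer)/ln(g autumn/g summer) = 1.23

ω noon = ω summer (g noon/g summer)^n = 1.15, so y = 53.6 %

The correction to the one number adds 2.5 percentage points. I also take n as my order in partner.

The forecast says “a reversible reaction with K≈4 fits”, and gives an order of 1 (0.75 to 1.35) and 55 % (48 % to 65 %).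

The flask gives an order of 1.2 and 55.2 %.

    2 partner ⇌ reagent dimer, settled at all times (3.520 M⁻¹)
    starting material + reagent dimer → target + partner (0.8820 M⁻¹ min⁻¹)
    starting material → decomposed substrate (0.06480 min⁻¹)
    starting material + partner ⇌ idle substrate-reagent adduct, settled at all times (5.000 M⁻¹)

In the noon run the odds come to 1.23, more than the 1.04 read in the summer run and less than the 1.75 read in the autumn run. From the start of the noon run, starting material stands partly as idle substrate-reagent adduct and partner partly as reagent dimer, the dimer carries starting material to target while decomposition to decomposed substrate runs beside it, and at 46 min target stands at 55.2 % of the starting material charged.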